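**Strategy**

Everything rests on a hidden symmetry at C4 of the epoxycyclohexenone ring (C1 ketone, C2 amide-bearing carbon): its two sp2 neighbours, ring carbon C3 and the first carbon of the trienamide chain, are both aldehyde-derived. The precursor is therefore an achiral, acyclic (Z)-enone that carries the finished dienamide on C2 and a 2-silyloxymalonaldehyde at C4. One amine-catalysed, enantiotopic-group-selective aldol condensation joins C2 to C3, closes the carbocycle, sets C4 and leaves the second formyl group as the handle for the triene. The freed C4 hydroxyl then steers epoxidation of C5=C6 (two stereocentres in one event), and Stille couplings complete the lower chain.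

Key step: step 10

Remark: ring atoms are numbered C1 (ketone), C2 (amide-bearing), C3 (ring CH=), C4 (carbinol), C5 and C6 (epoxide) throughout; the given enantiomer has C4 R, C5 S, C6 R with hydroxyl and epoxide oxygen syn, and compounds 1, 2, 5, 7, 8, 22, 25 and 28 are taken as commercial.

**Route**

Step 1
Reactants: 1 cyclohexanecarbaldehyde; 2 triethyl 4-phosphonocrotonate
Product: 3 ethyl (2E,4E)-5-cyclohexylpenta-2,4-dienoate
Conditions: LiHMDS, THF, −78 → 0 °C; aq. NH4Cl
Reagents that add atoms: none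
Why: Vinylogous Horner–Wadsworth–Emmons olefination of an α-branched aldehyde with the lithium anion of the phosphonocrotonate should give the E,E-dienoate, both double bonds being set under the thermodynamic preference of the stabilised phosphonate.

Step 2
Reactants: 3 ethyl (2E,4E)-5-cyclohexylpenta-2,4-dienoate
Product: 4 (2E,4E)-5-cyclohexylpenta-2,4-dienoic acid
Conditions: LiOH·H2O, THF/MeOH/H2O, rt; then aq. HCl
Reagents that add atoms: lithium hydroxide, [Li+].[OH-]
Why: Ester saponification; the conjugated dienoate carries no base-sensitive stereocentre.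

Step 3
Reactants: 4 (2E,4E)-5-cyclohexylpenta-2,4-dienoic acid; 5 2-amino-N-methoxy-N-methylacetamide hydrochloride
Product: 6 (2E,4E)-5-cyclohexyl-N-{2-[methoxy(methyl)amino]-2-oxoethyl}penta-2,4-dienamide
Conditions: EDC·HCl, HOBt (0.2 equiv), i-Pr2NEt, CH2Cl2, 0 °C → rt
Reagents that add atoms: none
Why: Carbodiimide amide coupling through the HOBt active ester, the amine being freed from its hydrochloride by the tertiary amine.

Step 4
Reactants: 7 2,2-dimethyl-1,3-dioxan-5-one; 8 ethynylmagnesium bromide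
Product: 9 5-ethynyl-2,2-dimethyl-1,3-dioxan-5-ol
Conditions: THF, 0 °C → rt; aq. NH4Cl
Reagents that add atoms: none
Why: Grignard 1,2-addition of an acetylide to an unhindered ketone; the carbinol carbon formed (later C4) bears two identical CH2O arms and is not yet a stereocentre.

Step 5
Reactants: 9 5-ethynyl-2,2-dimethyl-1,3-dioxan-5-ol
Product: 10 tert-butyl[(5-ethynyl-2,2-dimethyl-1,3-dioxan-5-yl)oxy]dimethylsilane
Conditions: TBSOTf, 2,6-lutidine, CH2Cl2, 0 °C
Reagents that add atoms: tert-butyldimethylsilyl trifluoromethanesulfonate, CC(C)(C)[Si](C)(C)OS(=O)(=O)C(F)(F)F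
Why: Silylation of a tertiary propargylic alcohol needs the silyl triflate and a hindered pyridine base; the silyl ether shields the C4 oxygen through the organometallic, oxidation and aldol steps.

Step 6
Reactants: 10 tert-butyl[(5-ethynyl-2,2-dimethyl-1,3-dioxan-5-yl)oxy]dimethylsilane; 6 (2E,4E)-5-cyclohexyl-N-{2-[methoxy(methyl)amino]-2-oxoethyl}penta-2,4-dienamide
Product: 12 (2E,4E)-N-{4-[5-(tert-butyldimethylsilyloxy)-2,2-dimethyl-1,3-dioxan-5-yl]-2-oxobut-3-yn-1-yl}-5-cyclohexylpenta-2,4-dienamide, via lithium acetylide 11 (not isolated)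
Conditions: 10 (2.3 equiv), n-BuLi (2.2 equiv), THF, −78 °C; then 6, −78 → −20 °C; aq. NH4Cl
Reagents that add atoms: none
Why: Weinreb ketone synthesis: the acetylide adds once because the chelated tetrahedral adduct survives until work-up; the first equivalent of acetylide is consumed by the amide N–H, which also protects the dienamide from conjugate addition, and the 10 so liberated is recovered.

Step 7
Reactants: 12 (2E,4E)-N-{4-[5-(tert-butyldimethylsilyloxy)-2,2-dimethyl-1,3-dioxan-5-yl]-2-oxobut-3-yn-1-yl}-5-cyclohexylpenta-2,4-dienamide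
Product: 13 (2E,4E)-N-[5-(tert-butyldimethylsilyloxy)-6-hydroxy-5-(hydroxymethyl)-2-oxohex-3-yn-1-yl]-5-cyclohexylpenta-2,4-dienamide
Conditions: PPTS, MeOH, rt
Reagents that add atoms: none
Why: Acid-catalysed transacetalisation to methanol removes the 1,3-dioxane acetonide while the tertiary TBS ether and the ynone should survive; the linear alkyne keeps both hydroxyls out of reach of the ketone.

Step 8
Reactants: 13 (2E,4E)-N-[5-(tert-butyldimethylsilyloxy)-6-hydroxy-5-(hydroxymethyl)-2-oxohex-3-yn-1-yl]-5-cyclohexylpenta-2,4-dienamide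
Product: 14 (2E,4E)-N-[5-(tert-butyldimethylsilyloxy)-5-formyl-2,6-dioxohex-3-yn-1-yl]-5-cyclohexylpenta-2,4-dienamide
Conditions: Dess–Martin periodinane (2.4 equiv), CH2Cl2, 0 °C → rt; used crude
Reagents that add atoms: none
Why: Dess–Martin oxidation converts both primary alcohols to aldehydes under neutral, non-nucleophilic conditions, which avoids retro-aldol loss of formaldehyde from the intermediate hydroxy aldehyde and deformylation of the 2,2-disubstituted malonaldehyde.

Step 9
Reactants: 14 (2E,4E)-N-[5-(tert-butyldimethylsilyloxy)-5-formyl-2,6-dioxohex-3-yn-1-yl]-5-cyclohexylpenta-2,4-dienamide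
Product: 15 (2E,4E)-N-[(3Z)-5-(tert-butyldimethylsilyloxy)-5-formyl-2,6-dioxohex-3-en-1-yl]-5-cyclohexylpenta-2,4-dienamide
Conditions: H2 (1 atm), Lindlar catalyst (Pd on CaCO3, poisoned with Pb(OAc)2), quinoline, EtOAc, 0 °C, dark; stopped after 1 equiv H2; used at once
Reagents that add atoms: none
Why: Lindlar semi-hydrogenation delivers hydrogen syn to the alkyne and should stop at the Z-enone, the alkyne being reduced much faster on the poisoned catalyst than the conjugated dienamide or the aldehydes.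

Step 10
Reactants: 15 (2E,4E)-N-[(3Z)-5-(tert-butyldimethylsilyloxy)-5-formyl-2,6-dioxohex-3-en-1-yl]-5-cyclohexylpenta-2,4-dienamide
Product: 18 (2E,4E)-N-[(3S)-3-(tert-butyldimethylsilyloxy)-3-formyl-6-oxocyclohexa-1,4-dien-1-yl]-5-cyclohexylpenta-2,4-dienamide, via proline dienamine 16 (not isolated), via ketol 17 (not isolated)
Conditions: (R)-proline (30 mol %), AcOH (1 equiv), DMF, 4 °C → rt, dark
Reagents that add atoms: none
Why: Proposed new method: (R)-proline condenses with the C1 ketone of 15 to the cross-conjugated dienamine 16, whose C2 terminus adds to one of the two enantiotopic formyl groups on C4 to give ketol 17, and loss of water through the enamine–iminium manifold installs the C2=C3 enamide double bond; the closest known reaction type is the proline-catalysed Hajos–Parrish–Eder–Sauer–Wiechert aldol condensation, in which a ketone enamine likewise chooses between two enantiotopic carbonyl groups on a quaternary carbon, here carried over from cyclic 1,3-diketones to an acyclic 2-silyloxymalonaldehyde. The six-membered carbocycle closes in the 6-(enolendo)-exo-trig mode. C4 is the only lasting new stereocentre and is set by the catalyst: in the accepted enamine–carboxylic acid transition-state model (anti enamine, acid hydrogen-bonded to the reacting formyl oxygen), with the silyloxy group pseudo-equatorial and antiperiplanar to the forming bond (polar Felkin–Anh arrangement), the R catalyst should lead to the S aldehyde 18, while the two transient centres of 17 vanish on dehydration. The step needs enantiotopic-group selectivity and site selectivity; the latter is secured because C2 is the only enolisable carbon of the ketone (C6 is vinylic) and the Z geometry of C5=C6 holds C2 within reach of C3. The silyl ether prevents hemiketal formation and α-ketol shifts, and the non-enolisable formyl groups cannot act as aldol donors.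

Step 11
Reactants: 18 (2E,4E)-N-[(3S)-3-(tert-butyldimethylsilyloxy)-3-formyl-6-oxocyclohexa-1,4-dien-1-yl]-5-cyclohexylpenta-2,4-dienamide
Product: 19 (2E,4E)-N-{(3S)-3-(tert-butyldimethylsilyloxy)-3-[(E)-2-iodoethenyl]-6-oxocyclohexa-1,4-dien-1-yl}-5-cyclohexylpenta-2,4-dienamide
Conditions: CrCl2 (8 equiv), CHI3 (3 equiv), THF, 0 °C → rt, dark
Reagents that add atoms: iodoform, IC(I)I
Why: Takai olefination: the geminal dichromium reagent formed from iodoform and CrCl2 adds to the aldehyde only (ketone, enamide and silyl ether are inert) and elimination gives the E-iodoalkene, the neutral medium avoiding nucleophile-induced loss of the formyl group from the cyclohexadienone.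

Step 12
Reactants: 19 (2E,4E)-N-{(3S)-3-(tert-butyldimethylsilyloxy)-3-[(E)-2-iodoethenyl]-6-oxocyclohexa-1,4-dien-1-yl}-5-cyclohexylpenta-2,4-dienamide
Product: 20 (2E,4E)-5-cyclohexyl-N-{(3S)-3-hydroxy-3-[(E)-2-iodoethenyl]-6-oxocyclohexa-1,4-dien-1-yl}penta-2,4-dienamide
Conditions: HF·pyridine, pyridine, THF, 0 °C → rt
Reagents that add atoms: none
Why: Fluoride cleavage of the tertiary silyl ether under buffered, weakly acidic conditions that leave the vinyl iodide and the cross-conjugated dienone untouched and are too mild for a dienone–phenol rearrangement.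

Step 13
Reactants: 20 (2E,4E)-5-cyclohexyl-N-{(3S)-3-hydroxy-3-[(E)-2-iodoethenyl]-6-oxocyclohexa-1,4-dien-1-yl}penta-2,4-dienamide
Product: 21 (2E,4E)-5-cyclohexyl-N-{(1R,5S,6S)-5-hydroxy-5-[(E)-2-iodoethenyl]-2-oxo-7-oxabicyclo[4.1.0]hept-3-en-3-yl}penta-2,4-dienamide
Conditions: t-BuOOH (decane solution), DBU, CH2Cl2, −20 → 0 °C
Reagents that add atoms: tert-butyl hydroperoxide, CC(C)(C)OO
Why: Weitz–Scheffer nucleophilic epoxidation: the peroxide anion adds to C5 of the more electrophilic, unsubstituted enone C5=C6 (C2=C3 is deactivated by the amide nitrogen) and the enolate closes onto oxygen; the C4 hydroxyl hydrogen-bonds the incoming peroxide and the larger iodoethenyl group shields the other face, so both new centres (C5 S, C6 R) should form syn to the hydroxyl in one event.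

Step 14
Reactants: 22 cyclopentane-1,3-dione
Product: 23 2-nitrocyclopentane-1,3-dione
Conditions: fuming HNO3, Et2O, −10 → 0 °C
Reagents that add atoms: nitric acid, O[N+](=O)[O-]
Why: Electrophilic nitration at the doubly activated C2 of the enolised cyclic 1,3-dione.

Step 15
Reactants: 23 2-nitrocyclopentane-1,3-dione
Product: 24 2-amino-3-hydroxycyclopent-2-en-1-one hydrochloride
Conditions: H2 (1 atm), Pd/C (10 %), conc. HCl, EtOH, rt
Reagents that add atoms: hydrogen chloride, Cl
Why: Catalytic hydrogenation of the nitro group to the amine, trapped as its hydrochloride so that the electron-rich aminoenol neither oxidises nor self-condenses.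

Step 16
Reactants: 25 (2E)-3-iodoprop-2-enoic acid; 24 2-amino-3-hydroxycyclopent-2-en-1-one hydrochloride
Product: 27 (2E)-N-(2-hydroxy-5-oxocyclopent-1-en-1-yl)-3-iodoprop-2-enamide, via acid chloride 26 (not isolated)
Conditions: (COCl)2, DMF (cat.), CH2Cl2, 0 °C → rt, concentrate; then 24, Et3N (3 equiv), THF/DMF, −20 → 0 °C
Reagents that add atoms: none
Why: N-Acylation of the weakly nucleophilic vinylogous-acid amine needs the acid chloride; any enol ester formed should pass its acyl group on to nitrogen, and acylation outruns addition–elimination at the β-iodo carbon at low temperature.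

Step 17
Reactants: 27 (2E)-N-(2-hydroxy-5-oxocyclopent-1-en-1-yl)-3-iodoprop-2-enamide; 28 (E)-1,2-bis(tributylstannyl)ethene
Product: 29 (2E,4E)-N-(2-hydroxy-5-oxocyclopent-1-en-1-yl)-5-(tributylstannyl)penta-2,4-dienamide
Conditions: 28 (3 equiv), PdCl2(MeCN)2 (5 mol %), DMF, rt, dark
Reagents that add atoms: none
Why: Stille coupling of the vinyl iodide with an excess of the symmetrical bis-stannane should give the mono-coupled dienylstannane with retention of both alkene geometries, the excess suppressing double coupling.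

Step 18
Reactants: 21 (2E,4E)-5-cyclohexyl-N-{(1R,5S,6S)-5-hydroxy-5-[(E)-2-iodoethenyl]-2-oxo-7-oxabicyclo[4.1.0]hept-3-en-3-yl}penta-2,4-dienamide; 29 (2E,4E)-N-(2-hydroxy-5-oxocyclopent-1-en-1-yl)-5-(tributylstannyl)penta-2,4-dienamide
Product: 30 (2E,4E)-5-cyclohexyl-N-[(1R,5R,6S)-5-hydroxy-5-{(1E,3E,5E)-7-[(2-hydroxy-5-oxocyclopent-1-en-1-yl)amino]-7-oxohepta-1,3,5-trien-1-yl}-2-oxo-7-oxabicyclo[4.1.0]hept-3-en-3-yl]penta-2,4-dienamide
Conditions: Pd2(dba)3 (5 mol %), AsPh3 (20 mol %), DMF, rt, dark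
Reagents that add atoms: none
Why: Stille coupling under ligand-accelerated, base-free conditions joins the two E-alkenyl partners with retention, and the neutral medium should tolerate the epoxy ketone, the tertiary alcohol and the acidic enol.

**Compound list**

1 | cyclohexanecarbaldehyde | O=CC1CCCCC1 | starting material
2 | triethyl 4-phosphonocrotonate | CCOC(=O)/C=C/CP(=O)(OCC)OCC | starting material
3 | ethyl (2E,4E)-5-cyclohexylpenta-2,4-dienoate | CCOC(=O)/C=C/C=C/C1CCCCC1 | intermediate
4 | (2E,4E)-5-cyclohexylpenta-2,4-dienoic acid | OC(=O)/C=C/C=C/C1CCCCC1 | intermediate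
5 | 2-amino-N-methoxy-N-methylacetamide hydrochloride | Cl.NCC(=O)N(C)OC | starting material
6 | (2E,4E)-5-cyclohexyl-N-{2-[methoxy(methyl)amino]-2-oxoethyl}penta-2,4-dienamide | CON(C)C(=O)CNC(=O)/C=C/C=C/C1CCCCC1 | intermediate
7 | 2,2-dimethyl-1,3-dioxan-5-one | CC1(C)OCC(=O)CO1 | starting material
8 | ethynylmagnesium bromide | C#C[Mg]Br | starting material
9 | 5-ethynyl-2,2-dimethyl-1,3-dioxan-5-ol | CC1(C)OCC(O)(C#C)CO1 | intermediate
10 | tert-butyl[(5-ethynyl-2,2-dimethyl-1,3-dioxan-5-yl)oxy]dimethylsilane | CC1(C)OCC(C#C)(O[Si](C)(C)C(C)(C)C)CO1 | intermediate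
11 | lithium acetylide of 10 | [Li]C#CC1(O[Si](C)(C)C(C)(C)C)COC(C)(C)OC1 | intermediate
12 | (2E,4E)-N-{4-[5-(tert-butyldimethylsilyloxy)-2,2-dimethyl-1,3-dioxan-5-yl]-2-oxobut-3-yn-1-yl}-5-cyclohexylpenta-2,4-dienamide | CC1(C)OCC(C#CC(=O)CNC(=O)/C=C/C=C/C2CCCCC2)(O[Si](C)(C)C(C)(C)C)CO1 | intermediate
13 | (2E,4E)-N-[5-(tert-butyldimethylsilyloxy)-6-hydroxy-5-(hydroxymethyl)-2-oxohex-3-yn-1-yl]-5-cyclohexylpenta-2,4-dienamide | OCC(CO)(O[Si](C)(C)C(C)(C)C)C#CC(=O)CNC(=O)/C=C/C=C/C1CCCCC1 | intermediate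
14 | (2E,4E)-N-[5-(tert-butyldimethylsilyloxy)-5-formyl-2,6-dioxohex-3-yn-1-yl]-5-cyclohexylpenta-2,4-dienamide | O=CC(C=O)(O[Si](C)(C)C(C)(C)C)C#CC(=O)CNC(=O)/C=C/C=C/C1CCCCC1 | intermediate
15 | (2E,4E)-N-[(3Z)-5-(tert-butyldimethylsilyloxy)-5-formyl-2,6-dioxohex-3-en-1-yl]-5-cyclohexylpenta-2,4-dienamide | O=CC(C=O)(O[Si](C)(C)C(C)(C)C)/C=C\C(=O)CNC(=O)/C=C/C=C/C1CCCCC1 | intermediate
16 | (R)-proline dienamine of 15 (enamine C1=C2, geometry not defined) | OC(=O)[C@H]1CCCN1C(=CNC(=O)/C=C/C=C/C1CCCCC1)/C=C\C(C=O)(C=O)O[Si](C)(C)C(C)(C)C | intermediate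
17 | (2E,4E)-N-[(3S)-3-(tert-butyldimethylsilyloxy)-3-formyl-2-hydroxy-6-oxocyclohex-4-en-1-yl]-5-cyclohexylpenta-2,4-dienamide (ketol, mixture at ring C1 and C2) | O=C(/C=C/C=C/C1CCCCC1)NC1C(O)[C@](O[Si](C)(C)C(C)(C)C)(C=O)C=CC1=O | intermediate
18 | (2E,4E)-N-[(3S)-3-(tert-butyldimethylsilyloxy)-3-formyl-6-oxocyclohexa-1,4-dien-1-yl]-5-cyclohexylpenta-2,4-dienamide | O=C(/C=C/C=C/C1CCCCC1)NC1=C[C@](O[Si](C)(C)C(C)(C)C)(C=O)C=CC1=O | intermediate
19 | (2E,4E)-N-{(3S)-3-(tert-butyldimethylsilyloxy)-3-[(E)-2-iodoethenyl]-6-oxocyclohexa-1,4-dien-1-yl}-5-cyclohexylpenta-2,4-dienamide | O=C(/C=C/C=C/C1CCCCC1)NC1=C[C@](O[Si](C)(C)C(C)(C)C)(/C=C/I)C=CC1=O | intermediate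
20 | (2E,4E)-5-cyclohexyl-N-{(3S)-3-hydroxy-3-[(E)-2-iodoethenyl]-6-oxocyclohexa-1,4-dien-1-yl}penta-2,4-dienamide | O=C(/C=C/C=C/C1CCCCC1)NC1=C[C@](O)(/C=C/I)C=CC1=O | intermediate
21 | (2E,4E)-5-cyclohexyl-N-{(1R,5S,6S)-5-hydroxy-5-[(E)-2-iodoethenyl]-2-oxo-7-oxabicyclo[4.1.0]hept-3-en-3-yl}penta-2,4-dienamide | O=C(/C=C/C=C/C1CCCCC1)NC1=C[C@](O)(/C=C/I)[C@H]2O[C@H]2C1=O | intermediate
22 | cyclopentane-1,3-dione | O=C1CCC(=O)C1 | starting material
23 | 2-nitrocyclopentane-1,3-dione | O=C1CCC(=O)C1[N+](=O)[O-] | intermediate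
24 | 2-amino-3-hydroxycyclopent-2-en-1-one hydrochloride | NC1=C(O)CCC1=O.Cl | intermediate
25 | (2E)-3-iodoprop-2-enoic acid | OC(=O)/C=C/I | starting material
26 | (2E)-3-iodoprop-2-enoyl chloride | ClC(=O)/C=C/I | intermediate
27 | (2E)-N-(2-hydroxy-5-oxocyclopent-1-en-1-yl)-3-iodoprop-2-enamide | O=C(/C=C/I)NC1=C(O)CCC1=O | intermediate
28 | (E)-1,2-bis(tributylstannyl)ethene | CCCC[Sn](CCCC)(CCCC)/C=C/[Sn](CCCC)(CCCC)CCCC | starting material
29 | (2E,4E)-N-(2-hydroxy-5-oxocyclopent-1-en-1-yl)-5-(tributylstannyl)penta-2,4-dienamide | O=C(/C=C/C=C/[Sn](CCCC)(CCCC)CCCC)NC1=C(O)CCC1=O | intermediate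
30 | (2E,4E)-5-cyclohexyl-N-[(1R,5R,6S)-5-hydroxy-5-{(1E,3E,5E)-7-[(2-hydroxy-5-oxocyclopent-1-en-1-yl)amino]-7-oxohepta-1,3,5-trien-1-yl}-2-oxo-7-oxabicyclo[4.1.0]hept-3-en-3-yl]penta-2,4-dienamide | O=C(/C=C/C=C/C1CCCCC1)NC1=C[C@](O)(/C=C/C=C/C=C/C(=O)NC2=C(O)CCC2=O)[C@H]2O[C@H]2C1=O | target

**Step count and risks**

Total step count: 18. Longest linear sequence: 12 steps (steps 1–3, 6–13 and 18); steps 4–5 and 14–17 are side branches.

Step 10 (Proposed new method). Three processes may defeat it: weak or reversed discrimination between the two formyl groups; Z-to-E isomerisation of the enone by reversible conjugate addition of the amine, after which the chain cannot cyclise; and amine-triggered loss of a formyl group from substrate or product, the latter driven by aromatisation. The fallback uses known chemistry, sets out from 13 and returns at 18; it sets the stereocentre before ring closure by enzymatic desymmetrisation. Lipase-catalysed mono-acetylation of diol 13 (vinyl acetate, immobilised Burkholderia cepacia lipase, MTBE; the enzyme is chosen from commercial panels for the required enantiotopic preference) should give (2E,4E)-N-[(5S)-6-acetoxy-5-(tert-butyldimethylsilyloxy)-5-(hydroxymethyl)-2-oxohex-3-yn-1-yl]-5-cyclohexylpenta-2,4-dienamide F1. Dess–Martin oxidation then gives the ynone aldehyde F2, and Lindlar semi-hydrogenation the Z-enone F3. An ordinary pyrrolidinium acetate-mediated aldol condensation, which has only one formyl group to attack and none to lose, gives the acetoxymethyl dienone F4. Lipase-mediated hydrolysis at pH 7 (no alkoxide, which would expel formaldehyde) gives the primary alcohol F5, and Dess–Martin oxidation returns to 18.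

Step 9. Over-reduction to the saturated ketone, competing reduction of the dienamide, and isomerisation of the Z-enone before use may occur. The fallback sets out from 10 and returns at 15; it fixes the Z geometry before the carbon–carbon bond is made and needs no hydrogenation. Iodination of alkyne 10 (N-iodosuccinimide, AgNO3 cat., acetone) gives the iodoalkyne F6, and diimide reduction (2-nitrobenzenesulfonyl hydrazide, Et3N) the (Z)-iodoalkene F7. Iodine–lithium exchange (t-BuLi, −78 °C) and addition of the vinyllithium to Weinreb amide 6 (its N–H deprotonated beforehand with i-PrMgCl) give the Z-enone acetonide F8. Methanolysis (PPTS, MeOH) gives the diol F9, which may rest as its cyclic hemiketal and is oxidised through the open form by Dess–Martin periodinane to 15.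

Step 11. Loss of the formyl group with aromatisation of the ring, or one-electron reduction of the cross-conjugated dienone by CrCl2, may compete with olefination. The fallback sets out from 18 and returns at 19; it uses a phosphorus ylide and no reducing metal. Stork–Zhao olefination (Ph3P=CHI from (iodomethyl)triphenylphosphonium iodide and NaHMDS, THF, −78 °C; the cycloaddition pathway forms no free alkoxide) should give the (Z)-iodoalkene F10, and iodine-catalysed photoequilibration (I2 cat., CH2Cl2, visible light) converts it into the more stable E isomer 19.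

Further compounds
F1 | step 10 | (2E,4E)-N-[(5S)-6-acetoxy-5-(tert-butyldimethylsilyloxy)-5-(hydroxymethyl)-2-oxohex-3-yn-1-yl]-5-cyclohexylpenta-2,4-dienamide | OC[C@](O[Si](C)(C)C(C)(C)C)(COC(C)=O)C#CC(=O)CNC(=O)/C=C/C=C/C1CCCCC1
F2 | step 10 | (2E,4E)-N-[(5R)-6-acetoxy-5-(tert-butyldimethylsilyloxy)-5-formyl-2-oxohex-3-yn-1-yl]-5-cyclohexylpenta-2,4-dienamide | O=C[C@](O[Si](C)(C)C(C)(C)C)(COC(C)=O)C#CC(=O)CNC(=O)/C=C/C=C/C1CCCCC1
F3 | step 10 | (2E,4E)-N-[(3Z,5R)-6-acetoxy-5-(tert-butyldimethylsilyloxy)-5-formyl-2-oxohex-3-en-1-yl]-5-cyclohexylpenta-2,4-dienamide | O=C[C@](O[Si](C)(C)C(C)(C)C)(COC(C)=O)/C=C\C(=O)CNC(=O)/C=C/C=C/C1CCCCC1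
F4 | step 10 | {(1S)-1-(tert-butyldimethylsilyloxy)-3-[(2E,4E)-5-cyclohexylpenta-2,4-dienamido]-4-oxocyclohexa-2,5-dien-1-yl}methyl acetate | O=C(/C=C/C=C/C1CCCCC1)NC1=C[C@](O[Si](C)(C)C(C)(C)C)(COC(C)=O)C=CC1=O
F5 | step 10 | (2E,4E)-N-[(3S)-3-(tert-butyldimethylsilyloxy)-3-(hydroxymethyl)-6-oxocyclohexa-1,4-dien-1-yl]-5-cyclohexylpenta-2,4-dienamide | O=C(/C=C/C=C/C1CCCCC1)NC1=C[C@](O[Si](C)(C)C(C)(C)C)(CO)C=CC1=O
F6 | step 9 | tert-butyl{[5-(iodoethynyl)-2,2-dimethyl-1,3-dioxan-5-yl]oxy}dimethylsilane | CC1(C)OCC(C#CI)(O[Si](C)(C)C(C)(C)C)CO1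
F7 | step 9 | tert-butyl({5-[(Z)-2-iodoethenyl]-2,2-dimethyl-1,3-dioxan-5-yl}oxy)dimethylsilane | CC1(C)OCC(/C=C\I)(O[Si](C)(C)C(C)(C)C)CO1
F8 | step 9 | (2E,4E)-N-{(3Z)-4-[5-(tert-butyldimethylsilyloxy)-2,2-dimethyl-1,3-dioxan-5-yl]-2-oxobut-3-en-1-yl}-5-cyclohexylpenta-2,4-dienamide | CC1(C)OCC(/C=C\C(=O)CNC(=O)/C=C/C=C/C2CCCCC2)(O[Si](C)(C)C(C)(C)C)CO1
F9 | step 9 | (2E,4E)-N-[(3Z)-5-(tert-butyldimethylsilyloxy)-6-hydroxy-5-(hydroxymethyl)-2-oxohex-3-en-1-yl]-5-cyclohexylpenta-2,4-dienamide | OCC(CO)(O[Si](C)(C)C(C)(C)C)/C=C\C(=O)CNC(=O)/C=C/C=C/C1CCCCC1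
F10 | step 11 | (2E,4E)-N-{(3S)-3-(tert-butyldimethylsilyloxy)-3-[(Z)-2-iodoethenyl]-6-oxocyclohexa-1,4-dien-1-yl}-5-cyclohexylpenta-2,4-dienamide | O=C(/C=C/C=C/C1CCCCC1)NC1=C[C@](O[Si](C)(C)C(C)(C)C)(/C=C\I)C=CC1=O
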